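**Retrosynthetic overview**
- Target ⇒ achiral 1,3-diketone 1-(4-hydroxy-3-methoxyphenyl)tetradecane-3,5-dione. Both carbinol centres are set together in the last step by a double asymmetric hydrogenation with [RuCl(p-cymene)((S)-BINAP)]Cl, instead of the usual aldol (or allylation) followed by a 1,3-directed reduction; no protecting groups.
- Diketone ⇒ its styryl (1,2-dehydro) analogue ⇒ vanillin + tridecane-2,4-dione (boron-templated condensation at the methyl terminus, then C=C hydrogenation).
- Tridecane-2,4-dione ⇒ dianion of pentane-2,4-dione + 1-bromooctane (terminal alkylation).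
- Rings: none is formed; the only ring, the aromatic one, is bought with vanillin.

Assumption: the boron chelates that form in step 2 are mixtures of borate species; each is drawn as its simplest member, the 1:1 dibutoxyboron chelate.

**Route**

Step 1
Reactants: 1 pentane-2,4-dione (acetylacetone); 2 n-octyl bromide (1-bromooctane)
Product: 4 tridecane-2,4-dione, via dilithium dianion of pentane-2,4-dione 3 (not isolated)
Conditions: LiN(iPr)2 (2.1 equiv), THF, 0 °C; then 2 (1.0 equiv), 0 °C to rt; aq. HCl work-up
Reagents that add atoms: none
Why: Dianion (Hauser-type) γ-alkylation of a 1,3-diketone: the second deprotonation creates the terminal carbanion of 3, which is far more nucleophilic than the doubly stabilised central carbon, so the primary bromide is taken up by SN2 at the methyl terminus only.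

Step 2
Reactants: 4 tridecane-2,4-dione; 5 vanillin (4-hydroxy-3-methoxybenzaldehyde)
Product: 8 (E)-1-(4-hydroxy-3-methoxyphenyl)tetradec-1-ene-3,5-dione, via dibutoxyboron chelate of tridecane-2,4-dione 6 (not isolated), via dibutoxyboron chelate of the styryl diketone 7 (not isolated)
Conditions: 4 (1.2 equiv), B2O3 (0.7 equiv), B(OBu)3 (2 equiv), EtOAc, 40 °C; then 5, n-BuNH2 (0.3 equiv, added slowly), 40 to 70 °C; then 0.5 M aq. HCl, 60 °C
Reagents that add atoms: none
Why: Pabon-type boron-templated Knoevenagel (aldol) condensation: chelation to boron in 6 blocks the central C3 methylene and makes the terminal positions vinylogously acidic, the amine-catalysed condensation with the aldehyde then occurs at the unhindered C1 methyl rather than the C5 methylene, dehydration gives the conjugated (E)-alkene in 7, and dilute acid releases 8.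

Step 3
Reactants: 8 (E)-1-(4-hydroxy-3-methoxyphenyl)tetradec-1-ene-3,5-dione
Product: 9 1-(4-hydroxy-3-methoxyphenyl)tetradecane-3,5-dione
Conditions: H2 (1 atm), 10% Pd/C (5 mol% Pd), EtOAc, rt, stopped after 1 equiv H2
Reagents that add atoms: none
Why: Heterogeneous catalytic hydrogenation: Pd/C at 1 atm saturates only the conjugated styryl C=C, while the enolised 1,3-diketone, the arene and the free phenol are inert under these conditions, so the step is a pure addition of H2.

Step 4
Reactants: 9 1-(4-hydroxy-3-methoxyphenyl)tetradecane-3,5-dione
Product: 12 (3S,5S)-1-(4-hydroxy-3-methoxyphenyl)tetradecane-3,5-diol (target), via (S)-5-hydroxy-3-ketone 10 (not isolated), via (S)-3-hydroxy-5-ketone 11 (not isolated)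
Conditions: H2 (50 bar), [RuCl(p-cymene)((S)-BINAP)]Cl (1 mol%), degassed MeOH, 50 °C, 48 h
Reagents that add atoms: none
Why: Noyori asymmetric hydrogenation of a 1,3-diketone with a BINAP complex of divalent ruthenium: whichever carbonyl reacts first is bound in a six-membered chelate with the second oxygen and the (S)-ligand directs hydride to give the (S)-carbinol (10 or 11), and the second, hydroxyl-chelated reduction is the matched case that gives the anti (3S,5S)-diol, the same sense in which the (R)-ligand turns pentane-2,4-dione into (R,R)-pentane-2,4-diol; both stereocentres are thus set by catalyst control in a pure addition of two H2.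

**Compound list**

1 | pentane-2,4-dione (acetylacetone) | CC(=O)CC(C)=O | starting material
2 | 1-bromooctane | CCCCCCCCBr | starting material
3 | dilithium 1,3-dianion of pentane-2,4-dione (drawn as the dienolate) | [Li+].[Li+].C=C([O-])C=C(C)[O-] | intermediate
4 | tridecane-2,4-dione | CCCCCCCCCC(=O)CC(C)=O | intermediate
5 | vanillin (4-hydroxy-3-methoxybenzaldehyde) | COc1cc(C=O)ccc1O | starting material
6 | dibutoxyboron chelate of tridecane-2,4-dione (2,2-dibutoxy-4-methyl-6-nonyl-1,3,2-dioxaborine) | CCCCCCCCCC1=CC(C)=[O+][B-](OCCCC)(OCCCC)O1 | intermediate
7 | dibutoxyboron chelate of the styryl diketone (2,2-dibutoxy-4-[(E)-2-(4-hydroxy-3-methoxyphenyl)ethenyl]-6-nonyl-1,3,2-dioxaborine) | CCCCCCCCCC1=CC(/C=C/c2ccc(O)c(OC)c2)=[O+][B-](OCCCC)(OCCCC)O1 | intermediate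
8 | (E)-1-(4-hydroxy-3-methoxyphenyl)tetradec-1-ene-3,5-dione (drawn as the diketo tautomer) | CCCCCCCCCC(=O)CC(=O)/C=C/c1ccc(O)c(OC)c1 | intermediate
9 | 1-(4-hydroxy-3-methoxyphenyl)tetradecane-3,5-dione | CCCCCCCCCC(=O)CC(=O)CCc1ccc(O)c(OC)c1 | intermediate
10 | (5S)-5-hydroxy-1-(4-hydroxy-3-methoxyphenyl)tetradecan-3-one | CCCCCCCCC[C@H](O)CC(=O)CCc1ccc(O)c(OC)c1 | intermediate
11 | (3S)-3-hydroxy-1-(4-hydroxy-3-methoxyphenyl)tetradecan-5-one | CCCCCCCCCC(=O)C[C@@H](O)CCc1ccc(O)c(OC)c1 | intermediate
12 | (3S,5S)-1-(4-hydroxy-3-methoxyphenyl)tetradecane-3,5-diol | CCCCCCCCC[C@H](O)C[C@@H](O)CCc1ccc(O)c(OC)c1 | target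

**Step count and risks**

Total step count: 4. Longest linear sequence: 4 (1 → 4 → 8 → 9 → 12).

The three steps most likely to fail, in order of risk:

Risk 1, step 4 (key step). The substrate is unsymmetrical, largely enolised and carries a free phenol, so the hydrogenation may stall after one reduction or give a lower anti:syn ratio than simple diketones. Any wrong-handed first reduction ends up mainly as the syn diastereomer, which can be separated, so the anti product should be of high ee. The fallback sets out from 9 and comes back at 12. It changes the second stereocentre from catalyst control to substrate control. The hydrogenation is run only to the mono-reduced stage (lower pressure and temperature, stopped after 1 equiv H2), and the mixture of 10 and 11, both (S)-configured, is isolated. An Evans–Saksena hydroxyl-directed reduction with Me4NBH(OAc)3 in MeCN/AcOH at −30 °C then delivers hydride intramolecularly, placing the new OH anti to the existing carbinol. Both regioisomers therefore converge on the same (3S,5S)-diol 12. No compound outside the compound list is made on this detour: none F0.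

Risk 2, step 2. The condensation may be only moderately yielding, with competing reaction at the C5 methylene or double condensation. The fallback sets out from 5 and comes back at 9, bypassing steps 1 to 3, and forms the C4–C5 bond by acylation instead of the C1–C2 bond by condensation. Claisen–Schmidt condensation of 5 with acetone (aq. NaOH, rt) gives (E)-4-(4-hydroxy-3-methoxyphenyl)but-3-en-2-one F1. Hydrogenation (H2, 10% Pd/C, EtOAc) gives 4-(4-hydroxy-3-methoxyphenyl)butan-2-one F2. A crossed Claisen acylation of its methyl group with methyl decanoate (NaH, 3.5 equiv, THF, reflux, then aq. HCl) gives 9. The excess base covers the phenol, and the product is held as its stabilised diketonate. This is kept as the fallback because self-aldol of the ketone is expected to lower the yield.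

Risk 3, step 1. The long-chain bromide reacts slowly, and over-alkylation or O-alkylation can erode the yield. The fallback sets out from 1 and comes back at 4, replacing alkylation by acylation and deacylation. C-acylation of 1 with decanoyl chloride (MgCl2, pyridine, CH2Cl2, 0 °C to rt) gives 3-decanoylpentane-2,4-dione F3. Retro-Claisen deacetylation (dilute aq. NaOH/EtOH, 0 °C to rt, then acidification) removes one of the two less hindered acetyl groups and leaves 4.

**Further compounds**

F0 | step 4 | none | none
F1 | step 2 | (E)-4-(4-hydroxy-3-methoxyphenyl)but-3-en-2-one | CC(=O)/C=C/c1ccc(O)c(OC)c1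
F2 | step 2 | 4-(4-hydroxy-3-methoxyphenyl)butan-2-one | CC(=O)CCc1ccc(O)c(OC)c1
F3 | step 1 | 3-decanoylpentane-2,4-dione | CCCCCCCCCC(=O)C(C(C)=O)C(C)=O
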